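**Retrosynthetic overview**

1. Target 15 ⇒ open-chain (9S)-tetraketide tert-butyl ester 12 (ring B bought). In one flask the freed C-9 carbinol oxygen closes onto the C-5 ketone to give ring C (a 2,3-dihydro-4H-pyran-4-one, stereocentre C–O bond retained); heating then expels t-BuOH to an acylketene whose 6π-electrocyclisation and tautomerisation build ring A.
2. 12 ⇒ C6–C7 acylation of the trianion of diketo ester 5 with the (S)-β-silyloxy Weinreb amide 11.
3. 5 ⇒ tert-butyl acetoacetate + geranyl bromide, then γ-acetylation. Geranyl sits on the carbon flanked by both future phenol carbons, so only the 6-geranyl isomer can form.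
4. 11 ⇒ methyl syringate via β-keto Weinreb amide 9 and Ru–TsDPEN asymmetric transfer hydrogenation (the only stereocentre).
5. Ring order: B (purchased) → C → A, the last two in the same operation.

Assumption: "geranyl" = (2E)-3,7-dimethylocta-2,6-dien-1-yl and TBS = tert-butyldimethylsilyl; C-2 of 3, 5, 12 and 13 is an uncontrolled centre that becomes an aromatic carbon and is left undefined; commercial LDA solution is used.

**Route**

Step 1
Reactants: 1 tert-butyl acetoacetate; 2 geranyl bromide
Product: 3 tert-butyl 2-geranylacetoacetate (racemic at C-2)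
Conditions: NaH (1.05 eq), THF, 0 °C; then 2, 0 °C → rt
Reagents that add atoms: geranyl bromide (2), BrC/C=C(\C)CCC=C(C)C
Why: Acetoacetic ester C-alkylation (SN2 of the stabilised sodium enolate on a primary allylic bromide) is fast and C-selective, leaves the E-alkene untouched, and the racemic C-2 centre is erased later on aromatisation.

Step 2
Reactants: 3 tert-butyl 2-geranylacetoacetate; 4 N-methoxy-N-methylacetamide
Product: 5 tert-butyl 2-geranyl-3,5-dioxohexanoate
Conditions: LDA (2.2 eq), THF, −78 → 0 °C; then 4, −78 → 0 °C; cold 1 M HCl quench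
Reagents that add atoms: N-methoxy-N-methylacetamide (4), CC(=O)N(C)OC
Why: The α,γ-dianion of a β-keto ester (Huckin–Weiler dianion) reacts only at its more basic terminal γ-carbon, and the Weinreb amide gives a chelated tetrahedral adduct that stops at the ketone (dianion Claisen-type acylation).

Step 3
Reactants: 6 methyl syringate; 7 tert-butyldimethylsilyl chloride
Product: 8 methyl 4-(tert-butyldimethylsilyloxy)-3,5-dimethoxybenzoate
Conditions: imidazole, DMF, rt
Reagents that add atoms: tert-butyldimethylsilyl chloride (7), CC(C)(C)[Si](C)(C)Cl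
Why: Corey silylation of the phenol masks the acidic ArOH for the enolate chemistry that follows.

Step 4
Reactants: 8 methyl 4-(tert-butyldimethylsilyloxy)-3,5-dimethoxybenzoate; 4 N-methoxy-N-methylacetamide
Product: 9 3-[4-(tert-butyldimethylsilyloxy)-3,5-dimethoxyphenyl]-N-methoxy-N-methyl-3-oxopropanamide
Conditions: 4 (2.3 eq), LDA (2.3 eq), THF, −78 °C; then 8, −78 → −20 °C; cold 1 M HCl quench
Reagents that add atoms: N-methoxy-N-methylacetamide (4), CC(=O)N(C)OC
Why: Crossed Claisen condensation of the lithium enolate of the Weinreb acetamide with a non-enolisable aryl ester, the product being protected from further attack as its β-keto amide enolate.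

Step 5
Reactants: 9 3-[4-(tert-butyldimethylsilyloxy)-3,5-dimethoxyphenyl]-N-methoxy-N-methyl-3-oxopropanamide
Product: 10 (3S)-3-[4-(tert-butyldimethylsilyloxy)-3,5-dimethoxyphenyl]-3-hydroxy-N-methoxy-N-methylpropanamide
Conditions: RuCl(p-cymene)[(S,S)-TsDPEN] (1 mol %), HCO2H/Et3N (5:2), CH2Cl2, 35 °C
Reagents that add atoms: none
Why: Noyori asymmetric transfer hydrogenation of an aryl ketone, in which the (S,S)-TsDPEN–Ru hydride attacks through the CH/π-organised six-membered transition state on the same face as in acetophenone → (S)-1-phenylethanol, and since OH > aryl > CH2 here as well the new carbinol is (S) (≥95% ee expected).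

Step 6
Reactants: 10 (3S)-3-[4-(tert-butyldimethylsilyloxy)-3,5-dimethoxyphenyl]-3-hydroxy-N-methoxy-N-methylpropanamide; 7 tert-butyldimethylsilyl chloride
Product: 11 (3S)-3-(tert-butyldimethylsilyloxy)-3-[4-(tert-butyldimethylsilyloxy)-3,5-dimethoxyphenyl]-N-methoxy-N-methylpropanamide
Conditions: imidazole, DMF, rt
Reagents that add atoms: tert-butyldimethylsilyl chloride (7), CC(C)(C)[Si](C)(C)Cl
Why: Silylation of the secondary benzylic alcohol blocks retro-aldol and premature cyclisation in the polyanion coupling, re-silylates any phenol freed in step 5, and does not touch the stereocentre.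

Step 7
Reactants: 5 tert-butyl 2-geranyl-3,5-dioxohexanoate; 11 (3S)-3-(tert-butyldimethylsilyloxy)-3-[4-(tert-butyldimethylsilyloxy)-3,5-dimethoxyphenyl]-N-methoxy-N-methylpropanamide
Product: 12 tert-butyl (9S)-9-(tert-butyldimethylsilyloxy)-9-[4-(tert-butyldimethylsilyloxy)-3,5-dimethoxyphenyl]-2-geranyl-3,5,7-trioxononanoate
Conditions: 5 (1.3 eq), LDA (4.0 eq), THF, −78 → 0 °C; then 11, −78 → −30 °C; inverse quench into cold 1 M HCl (pH 5); used after a short silica plug
Reagents that add atoms: none
Why: Harris-type polyanion acylation, in which the trianion of the 3,5-diketo ester reacts through its least stabilised terminal C-6 carbanion and the N,O-chelated Weinreb adduct prevents over-addition and keeps the acidic tetraketide masked until the quench, the (S)-centre β to the reacting carbonyl being untouched.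

Step 8
Reactants: 12 tert-butyl (9S)-9-(tert-butyldimethylsilyloxy)-9-[4-(tert-butyldimethylsilyloxy)-3,5-dimethoxyphenyl]-2-geranyl-3,5,7-trioxononanoate
Product: 15 (2S)-6-geranyl-5,7-dihydroxy-2-(4-hydroxy-3,5-dimethoxyphenyl)chroman-4-one (target CNP0372687.1), via dihydropyranone tert-butyl ester 13 (not isolated), via acylketene 14 (not isolated)
Conditions: (i) 48% aq. HF, MeCN, 0 → 23 °C; NaHCO3 work-up, toluene azeotrope, no purification; (ii) PhMe (5 mM), 110 °C, N2 sweep
Reagents that add atoms: none
Why: Proposed new method: HF removes both silyl groups and the freed (S)-carbinol adds to the δ-ketone and dehydrates (known δ-hydroxy-β-diketone → 2,3-dihydro-4H-pyran-4-one cyclodehydration, which keeps the C–O bond at the stereocentre and fixes which oxygen becomes O-1), then on heating the tert-butyl β-keto ester expels tert-butanol to an acylketene (as in thermal transacetoacetylation) whose enol is a dienylketene that undergoes 6π-electrocyclisation and tautomerises to the phloroglucinol ring (closest known reaction: the dienylketene → phenol stage of the Danheiser benzannulation), O-trapping to a pyrone being impossible because the only suitably placed enol oxygen is already the ring-C ether.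

**Compound list**

1 | tert-butyl acetoacetate | CC(=O)CC(=O)OC(C)(C)C | starting material
2 | geranyl bromide, (2E)-1-bromo-3,7-dimethylocta-2,6-diene | BrC/C=C(\C)CCC=C(C)C | starting material
3 | tert-butyl 2-geranylacetoacetate (racemic at C-2) | CC(=O)C(C/C=C(\C)CCC=C(C)C)C(=O)OC(C)(C)C | intermediate
4 | N-methoxy-N-methylacetamide | CC(=O)N(C)OC | starting material
5 | tert-butyl 2-geranyl-3,5-dioxohexanoate (keto/enol mixture, racemic at C-2) | CC(=O)CC(=O)C(C/C=C(\C)CCC=C(C)C)C(=O)OC(C)(C)C | intermediate
6 | methyl syringate (methyl 4-hydroxy-3,5-dimethoxybenzoate) | COC(=O)c1cc(OC)c(O)c(OC)c1 | starting material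
7 | tert-butyldimethylsilyl chloride | CC(C)(C)[Si](C)(C)Cl | starting material
8 | methyl 4-(tert-butyldimethylsilyloxy)-3,5-dimethoxybenzoate | COC(=O)c1cc(OC)c(O[Si](C)(C)C(C)(C)C)c(OC)c1 | intermediate
9 | 3-[4-(TBS-oxy)-3,5-dimethoxyphenyl]-N-methoxy-N-methyl-3-oxopropanamide | CON(C)C(=O)CC(=O)c1cc(OC)c(O[Si](C)(C)C(C)(C)C)c(OC)c1 | intermediate
10 | (3S)-3-[4-(TBS-oxy)-3,5-dimethoxyphenyl]-3-hydroxy-N-methoxy-N-methylpropanamide | CON(C)C(=O)C[C@H](O)c1cc(OC)c(O[Si](C)(C)C(C)(C)C)c(OC)c1 | intermediate
11 | (3S)-3-(TBS-oxy)-3-[4-(TBS-oxy)-3,5-dimethoxyphenyl]-N-methoxy-N-methylpropanamide | CON(C)C(=O)C[C@H](O[Si](C)(C)C(C)(C)C)c1cc(OC)c(O[Si](C)(C)C(C)(C)C)c(OC)c1 | intermediate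
12 | tert-butyl (9S)-9-(TBS-oxy)-9-[4-(TBS-oxy)-3,5-dimethoxyphenyl]-2-geranyl-3,5,7-trioxononanoate (C-2 epimers, keto/enol mixture) | CC(C)(C)OC(=O)C(C/C=C(\C)CCC=C(C)C)C(=O)CC(=O)CC(=O)C[C@H](O[Si](C)(C)C(C)(C)C)c1cc(OC)c(O[Si](C)(C)C(C)(C)C)c(OC)c1 | intermediate
13 | tert-butyl 2-geranyl-4-[(2S)-2-(4-hydroxy-3,5-dimethoxyphenyl)-4-oxo-3,4-dihydro-2H-pyran-6-yl]-3-oxobutanoate | CC(C)(C)OC(=O)C(C/C=C(\C)CCC=C(C)C)C(=O)CC1=CC(=O)C[C@@H](c2cc(OC)c(O)c(OC)c2)O1 | intermediate (not isolated)
14 | 2-geranyl-4-[(2S)-2-(4-hydroxy-3,5-dimethoxyphenyl)-4-oxo-3,4-dihydro-2H-pyran-6-yl]-3-oxobut-1-en-1-one (acylketene) | O=C=C(C/C=C(\C)CCC=C(C)C)C(=O)CC1=CC(=O)C[C@@H](c2cc(OC)c(O)c(OC)c2)O1 | intermediate (not isolated)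
15 | (2S)-6-geranyl-5,7-dihydroxy-2-(4-hydroxy-3,5-dimethoxyphenyl)chroman-4-one | COc1cc([C@@H]2CC(=O)c3c(cc(O)c(C/C=C(\C)CCC=C(C)C)c3O)O2)cc(OC)c1O | target

**Step count**

Total: 8 steps. Longest linear sequence: 6 steps (6 → 8 → 9 → 10 → 11 → 12 → 15, steps 3–8); the other branch (1 → 3 → 5) is 2 steps.

**The three steps most likely to fail, with fallbacks**

Step 8 is the most exposed. The α-branched tert-butyl ester may need more than 110 °C to release the ketene, adventitious water would divert the ketene to a decarboxylated methyl ketone, and a hot solution of the free 4-hydroxybenzylic ether could lose some ee. The fallback replaces thermolysis by carboxyl activation at or below room temperature. It sets out from 13, isolated after the HF stage. TMSOTf/2,6-lutidine (CH2Cl2, 0 °C, then pH 7 buffer) cleaves the tert-butyl ester to the β-keto acid 2-geranyl-4-[(2S)-2-(4-hydroxy-3,5-dimethoxyphenyl)-4-oxo-3,4-dihydro-2H-pyran-6-yl]-3-oxobutanoic acid F1. This is used at once: EDC·HCl (CH2Cl2, 0 °C → rt) dehydrates it to the same acylketene, so the fallback comes back to the route at 14 and hence 15.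

Step 7 is next. The strongly basic trianion may deprotonate 11 α to the amide and expel silyloxide (giving the cinnamoyl amide), or simply add sluggishly. The fallback swaps the Claisen-type acylation for aldol addition and oxidation, and sets out from 11. DIBAL-H (THF, −78 °C) gives the aldehyde (3S)-3-(tert-butyldimethylsilyloxy)-3-[4-(tert-butyldimethylsilyloxy)-3,5-dimethoxyphenyl]propanal F2, which reacts with the trianion of 5 at −78 °C faster than it is enolised. The product is the aldol tert-butyl (9S)-9-(tert-butyldimethylsilyloxy)-9-[4-(tert-butyldimethylsilyloxy)-3,5-dimethoxyphenyl]-2-geranyl-7-hydroxy-3,5-dioxononanoate F3 (C-7 epimers). Dess–Martin periodinane (NaHCO3, CH2Cl2, 0 °C) oxidises it, and the fallback comes back at 12.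

Step 2 is third. The dianion of 3 can enolise the acetamide 4 instead of adding to it, giving low conversion. The fallback again uses an aldehyde that cannot be lost to proton transfer, and sets out from 3. The dianion (LDA, 2.2 eq) is treated with acetaldehyde at −78 °C to give tert-butyl 2-geranyl-5-hydroxy-3-oxohexanoate F4. Dess–Martin oxidation then returns the route to 5.

**Further compounds**

F1 | step 8 | 2-geranyl-4-[(2S)-2-(4-hydroxy-3,5-dimethoxyphenyl)-4-oxo-3,4-dihydro-2H-pyran-6-yl]-3-oxobutanoic acid | OC(=O)C(C/C=C(\C)CCC=C(C)C)C(=O)CC1=CC(=O)C[C@@H](c2cc(OC)c(O)c(OC)c2)O1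
F2 | step 7 | (3S)-3-(tert-butyldimethylsilyloxy)-3-[4-(tert-butyldimethylsilyloxy)-3,5-dimethoxyphenyl]propanal | O=CC[C@H](O[Si](C)(C)C(C)(C)C)c1cc(OC)c(O[Si](C)(C)C(C)(C)C)c(OC)c1
F3 | step 7 | tert-butyl (9S)-9-(tert-butyldimethylsilyloxy)-9-[4-(tert-butyldimethylsilyloxy)-3,5-dimethoxyphenyl]-2-geranyl-7-hydroxy-3,5-dioxononanoate | CC(C)(C)OC(=O)C(C/C=C(\C)CCC=C(C)C)C(=O)CC(=O)CC(O)C[C@H](O[Si](C)(C)C(C)(C)C)c1cc(OC)c(O[Si](C)(C)C(C)(C)C)c(OC)c1
F4 | step 2 | tert-butyl 2-geranyl-5-hydroxy-3-oxohexanoate | CC(O)CC(=O)C(C/C=C(\C)CCC=C(C)C)C(=O)OC(C)(C)C
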